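**Plan**
Cuts, in retrosynthetic order: bridge CH2–C3 of the pyranone; C5–C(=O) of the isobutyryl group; the isopropenyl C=C (back to a silylated tertiary carbinol); last, O1–C7a and C3–C3a of the dihydrofuran together.
Enabling feature (benzofuran numbering): C7a (bearing O1) and C3a (bearing the C3 methylene) are adjacent on the benzene ring. C7, the other neighbour of C7a, already holds the bridge carbon. This is the ipso/ortho pattern of an aryl iodide with one ortho site blocked and one ortho C–H open.
Forward: 5-iodoresorcinol supplies the benzene ring and receives the bridge carbon beside iodine; the dihydrofuran ring is annulated in one palladium/norbornene step; acyl group and alkene follow. The pyranone ring is made separately from pentan-3-one and malonyl dichloride and is joined last through an ortho-quinone methide.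
Stereochemistry: the only centre, C2 (R), is fixed by hydrolytic kinetic resolution of the terminal epoxide. Its C–O bond becomes C2–O1 without being broken, and no later step touches it.

Key step: step 8

Remark: benzofuran numbering (O1, C2, C3, C3a, C4–C7, C7a) is used for all bicyclic compounds; MOM = methoxymethyl, TES = triethylsilyl.
Assumption: the (S,S)-cobalt–salen catalyst is taken to spare the epoxide enantiomer that corresponds in space to (S)-propylene oxide; because CMe2OTES outranks the ring CH2 in the sequence rule, that enantiomer carries the descriptor R here.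

Step 1
Reactants: 1 5-iodobenzene-1,3-diol
Product: 3 2,4-dihydroxy-6-iodobenzaldehyde, via aryl iminium dichlorophosphate 2 (not isolated)
Conditions: POCl3, DMF, MeCN, 0 °C → rt; then H2O, 50 °C
Reagents that add atoms: N,N-dimethylformamide, CN(C)C=O; water, O
Why: Vilsmeier–Haack formylation of a resorcinol goes to the carbon para to one hydroxyl and ortho to the other rather than to the crowded carbon between both, as with orcinol and 5-halo-1,3-dialkoxybenzenes, which places the future bridge carbon beside iodine before hydrolysis of 2 releases the aldehyde.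

Step 2
Reactants: 3 2,4-dihydroxy-6-iodobenzaldehyde
Product: 4 2-iodo-4,6-bis(methoxymethoxy)benzaldehyde
Conditions: NaH, MOMCl, DMF, 0 °C → rt
Reagents that add atoms: chloromethyl methyl ether (MOMCl), COCCl
Why: Williamson-type alkylation of the bis-phenoxide, with a strong base because the hydroxyl hydrogen-bonded to the aldehyde reacts sluggishly under amine bases; MOM ethers tolerate base, palladium and butyllithium and later direct the lithiation of step 9.

Step 3
Reactants: 4 2-iodo-4,6-bis(methoxymethoxy)benzaldehyde
Product: 5 [2-iodo-4,6-bis(methoxymethoxy)phenyl]methanol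
Conditions: NaBH4, MeOH–THF, 0 °C
Reagents that add atoms: none
Why: Borohydride reduction of an aryl aldehyde, placed after phenol protection so that no ortho-quinone methide can form and be over-reduced to a methyl group, with the C–I bond inert.

Step 4
Reactants: 5 [2-iodo-4,6-bis(methoxymethoxy)phenyl]methanol
Product: 6 1-iodo-2-(methoxymethyl)-3,5-bis(methoxymethoxy)benzene
Conditions: NaH, MeI, THF, 0 °C → rt
Reagents that add atoms: iodomethane, CI
Why: Williamson etherification gives a small ortho blocking group that is stable to base and organolithium reagents for step 8 and later serves as the leaving group of the ortho-quinone methide precursor in step 14.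

Step 5
Reactants: 7 2-methylbut-3-en-2-ol
Product: 8 triethyl[(2-methylbut-3-en-2-yl)oxy]silane
Conditions: TESOTf, 2,6-lutidine, CH2Cl2, 0 °C
Reagents that add atoms: triethylsilyl trifluoromethanesulfonate, CC[Si](CC)(CC)OS(=O)(=O)C(F)(F)F
Why: Silylation of a tertiary alcohol with the silyl triflate/hindered pyridine pair, so that the alcohol can neither bind palladium nor compete as an oxygen nucleophile in step 8 and the small epoxide becomes easy to handle.

Step 6
Reactants: 8 triethyl[(2-methylbut-3-en-2-yl)oxy]silane
Product: 9 rac-triethyl{[2-(oxiran-2-yl)propan-2-yl]oxy}silane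
Conditions: mCPBA, CH2Cl2, 0 °C → rt
Reagents that add atoms: 3-chloroperoxybenzoic acid (mCPBA), O=C(OO)c1cccc(Cl)c1
Why: Prilezhaev epoxidation of the only alkene; the new stereocentre forms without control (racemate) and is resolved in step 7.

Step 7
Reactants: 9 rac-triethyl{[2-(oxiran-2-yl)propan-2-yl]oxy}silane
Product: 10 triethyl({2-[(2R)-oxiran-2-yl]propan-2-yl}oxy)silane
Conditions: (S,S)-(salen)Co(OAc) (2 mol %; salen = N,N'-bis(3,5-di-tert-butylsalicylidene)cyclohexane-1,2-diaminate), H2O (0.55 equiv), THF, 0 °C → rt
Reagents that add atoms: none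
Why: Hydrolytic kinetic resolution, in which the trivalent cobalt–salen catalyst activates epoxide and water cooperatively and should hydrolyse the S enantiomer much faster, as known for terminal epoxides including tert-alkyl-substituted ones, so that (R)-10 remains and the only stereocentre of the target is fixed here.

Step 8
Reactants: 6 1-iodo-2-(methoxymethyl)-3,5-bis(methoxymethoxy)benzene; 10 triethyl({2-[(2R)-oxiran-2-yl]propan-2-yl}oxy)silane
Product: 11 triethyl({2-[(2R)-7-(methoxymethyl)-4,6-bis(methoxymethoxy)-2,3-dihydro-1-benzofuran-2-yl]propan-2-yl}oxy)silane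
Conditions: 10 (1.5 equiv), Pd(OAc)2 (10 mol %), XPhos (20 mol %), potassium norborn-5-ene-2-carboxylate (50 mol %), K2CO3 (2 equiv), NMP, 80 °C, argon
Reagents that add atoms: none
Why: Zerovalent palladium (from Pd(OAc)2 and XPhos) inserts into the C–I bond of 6, the norbornene inserts into the aryl–palladium bond, and base-assisted palladation of the single free ortho C–H gives an aryl–norbornyl palladacycle of divalent palladium. This palladacycle opens 10 by SN2 attack at the unsubstituted CH2 to reach tetravalent palladium, and aryl–alkyl reductive elimination forms C3–C3a. With both ortho positions now filled the norbornene is expelled by β-carbon elimination, the freed secondary alkoxide binds the arylpalladium centre, and the dihydrofuran ring closes by C(aryl)–O reductive elimination from the six-membered oxapalladacycle (O1–C7a), a closure that the bulky phosphine favours over β-hydride loss. The closest known reaction is the Catellani-type annulation of ortho-substituted aryl iodides with terminal epoxides to 2-substituted 2,3-dihydrobenzofurans. No stereocentre is created, since C2 is the epoxide carbon whose C–O bond is never broken, so the R configuration of 10 is carried into 11 unchanged. The step needs site selectivity, secured by the CH2OMe group that blocks the second ortho carbon, attack at the epoxide CH2 only, secured by the quaternary CMe2OTES group that shields the CH, and access to a C–H flanked by an OMOM group, helped by the freedom of that acetal chain to turn towards the unsubstituted ring carbon on its other side.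

Step 9
Reactants: 11 triethyl({2-[(2R)-7-(methoxymethyl)-4,6-bis(methoxymethoxy)-2,3-dihydro-1-benzofuran-2-yl]propan-2-yl}oxy)silane; 12 isobutyric anhydride
Product: 14 1-[(2R)-7-(methoxymethyl)-4,6-bis(methoxymethoxy)-2-{2-[(triethylsilyl)oxy]propan-2-yl}-2,3-dihydro-1-benzofuran-5-yl]-2-methylpropan-1-one, via C5 aryllithium 13 (not isolated)
Conditions: n-BuLi (1.2 equiv), THF, 0 °C; then cannulated into 12 (3 equiv), THF, −78 → 0 °C
Reagents that add atoms: none
Why: Directed ortho-metalation removes the only aromatic hydrogen, which lies between two lithium-chelating MOM ethers, and inverse addition of 13 to excess anhydride (acylation of an aryllithium) should stop at the ketone because its two ortho substituents shield it; the step is run while the side chain is still a silyl ether so that no allylic C–H competes.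

Step 10
Reactants: 14 1-[(2R)-7-(methoxymethyl)-4,6-bis(methoxymethoxy)-2-{2-[(triethylsilyl)oxy]propan-2-yl}-2,3-dihydro-1-benzofuran-5-yl]-2-methylpropan-1-one
Product: 15 1-[(2R)-2-(2-hydroxypropan-2-yl)-7-(methoxymethyl)-4,6-bis(methoxymethoxy)-2,3-dihydro-1-benzofuran-5-yl]-2-methylpropan-1-one
Conditions: TBAF, THF, 0 °C → rt
Reagents that add atoms: none
Why: Fluoride-induced desilylation driven by the Si–F bond, to which the MOM ethers, the methyl ether, the hindered ketone and C2 are inert.

Step 11
Reactants: 15 1-[(2R)-2-(2-hydroxypropan-2-yl)-7-(methoxymethyl)-4,6-bis(methoxymethoxy)-2,3-dihydro-1-benzofuran-5-yl]-2-methylpropan-1-one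
Product: 17 1-[(2R)-7-(methoxymethyl)-4,6-bis(methoxymethoxy)-2-(prop-1-en-2-yl)-2,3-dihydro-1-benzofuran-5-yl]-2-methylpropan-1-one, via tertiary sulfamate salt 16 (not isolated)
Conditions: Burgess reagent (MeO2CN(−)SO2N(+)Et3, 2 equiv), toluene, rt → 60 °C
Reagents that add atoms: none
Why: Burgess dehydration by thermal syn elimination (Ei) of 16, in which six methyl hydrogens against one C2–H and the eclipsing strain needed to bring C2–H syn to the leaving group favour the isopropenyl isomer, the outcome known for 2-(2-hydroxypropan-2-yl)dihydrobenzofurans, while the neutral medium spares the acetals and C2.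

Step 12
Reactants: 18 pentan-3-one
Product: 19 trimethyl(pent-2-en-3-yloxy)silane
Conditions: TMSOTf, Et3N, CH2Cl2, 0 °C
Reagents that add atoms: trimethylsilyl trifluoromethanesulfonate, C[Si](C)(C)OS(=O)(=O)C(F)(F)F
Why: Soft enolisation and O-silylation of a symmetrical ketone, so that no regiochemical question arises and the double-bond geometry is irrelevant for step 13.

Step 13
Reactants: 19 trimethyl(pent-2-en-3-yloxy)silane; 20 malonyl dichloride
Product: 22 6-ethyl-4-hydroxy-5-methyl-2H-pyran-2-one, via 4-methyl-3,5-dioxoheptanoyl chloride 21 (not isolated)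
Conditions: Et2O, −78 °C → rt
Reagents that add atoms: none
Why: C-acylation of the silyl enol ether by one acid chloride gives 21, whose enol oxygen closes on the second acid chloride, the known annulation of ketone silyl enol ethers with malonyl dichloride to 5,6-disubstituted 4-hydroxy-2-pyranones.

Step 14
Reactants: 17 1-[(2R)-7-(methoxymethyl)-4,6-bis(methoxymethoxy)-2-(prop-1-en-2-yl)-2,3-dihydro-1-benzofuran-5-yl]-2-methylpropan-1-one; 22 6-ethyl-4-hydroxy-5-methyl-2H-pyran-2-one
Product: 25 3-{[(2R)-4,6-dihydroxy-5-(2-methylpropanoyl)-2-(prop-1-en-2-yl)-2,3-dihydro-1-benzofuran-7-yl]methyl}-6-ethyl-4-hydroxy-5-methyl-2H-pyran-2-one (target), via 7-(methoxymethyl) diphenol 23 (not isolated), via ortho-quinone methide 24 (not isolated)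
Conditions: (a) conc. aq. HCl (cat.), MeOH, 40 °C, then evaporation; (b) 22 (2 equiv), p-TsOH·H2O (20 mol %), MeCN, 40 °C
Reagents that add atoms: none
Why: Acid-catalysed acetal exchange with methanol removes the two ketone-flanking aryl MOM groups and the formaldehyde acetal is evaporated before the pyranone is added, after which acid-induced loss of methanol from the ortho-hydroxybenzyl ether 23 gives 24, which the only nucleophilic carbon of 22 (C3) captures in the Michael-type Friedel–Crafts benzylation known for 4-hydroxy-2-pyranones, with C2 not involved.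

**Compound list**
1 | 5-iodobenzene-1,3-diol | Oc1cc(O)cc(I)c1 | starting material
2 | N-[(2,4-dihydroxy-6-iodophenyl)methylidene]-N-methylmethanaminium dichlorophosphate | C[N+](C)=Cc1c(O)cc(O)cc1I.[O-]P(=O)(Cl)Cl | intermediate (not isolated)
3 | 2,4-dihydroxy-6-iodobenzaldehyde | O=Cc1c(O)cc(O)cc1I | intermediate
4 | 2-iodo-4,6-bis(methoxymethoxy)benzaldehyde | O=Cc1c(OCOC)cc(OCOC)cc1I | intermediate
5 | [2-iodo-4,6-bis(methoxymethoxy)phenyl]methanol | OCc1c(OCOC)cc(OCOC)cc1I | intermediate
6 | 1-iodo-2-(methoxymethyl)-3,5-bis(methoxymethoxy)benzene | COCc1c(OCOC)cc(OCOC)cc1I | intermediate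
7 | 2-methylbut-3-en-2-ol | C=CC(C)(C)O | starting material
8 | triethyl[(2-methylbut-3-en-2-yl)oxy]silane | C=CC(C)(C)O[Si](CC)(CC)CC | intermediate
9 | rac-triethyl{[2-(oxiran-2-yl)propan-2-yl]oxy}silane | CC[Si](CC)(CC)OC(C)(C)C1CO1 | intermediate
10 | triethyl({2-[(2R)-oxiran-2-yl]propan-2-yl}oxy)silane | CC[Si](CC)(CC)OC(C)(C)[C@H]1CO1 | intermediate
11 | triethyl({2-[(2R)-7-(methoxymethyl)-4,6-bis(methoxymethoxy)-2,3-dihydro-1-benzofuran-2-yl]propan-2-yl}oxy)silane | CC[Si](CC)(CC)OC(C)(C)[C@H]1Cc2c(OCOC)cc(OCOC)c(COC)c2O1 | intermediate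
12 | isobutyric anhydride | CC(C)C(=O)OC(=O)C(C)C | starting material
13 | (2R)-5-lithio derivative of 11 | CC[Si](CC)(CC)OC(C)(C)[C@H]1Cc2c(OCOC)c([Li])c(OCOC)c(COC)c2O1 | intermediate (not isolated)
14 | 1-[(2R)-7-(methoxymethyl)-4,6-bis(methoxymethoxy)-2-{2-[(triethylsilyl)oxy]propan-2-yl}-2,3-dihydro-1-benzofuran-5-yl]-2-methylpropan-1-one | CC[Si](CC)(CC)OC(C)(C)[C@H]1Cc2c(OCOC)c(C(=O)C(C)C)c(OCOC)c(COC)c2O1 | intermediate
15 | 1-[(2R)-2-(2-hydroxypropan-2-yl)-7-(methoxymethyl)-4,6-bis(methoxymethoxy)-2,3-dihydro-1-benzofuran-5-yl]-2-methylpropan-1-one | CC(C)(O)[C@H]1Cc2c(OCOC)c(C(=O)C(C)C)c(OCOC)c(COC)c2O1 | intermediate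
16 | triethylammonium salt of the N-(methoxycarbonyl)sulfamate ester of 15 | COC(=O)[N-]S(=O)(=O)OC(C)(C)[C@H]1Cc2c(OCOC)c(C(=O)C(C)C)c(OCOC)c(COC)c2O1.CC[NH+](CC)CC | intermediate (not isolated)
17 | 1-[(2R)-7-(methoxymethyl)-4,6-bis(methoxymethoxy)-2-(prop-1-en-2-yl)-2,3-dihydro-1-benzofuran-5-yl]-2-methylpropan-1-one | C=C(C)[C@H]1Cc2c(OCOC)c(C(=O)C(C)C)c(OCOC)c(COC)c2O1 | intermediate
18 | pentan-3-one | CCC(=O)CC | starting material
19 | trimethyl(pent-2-en-3-yloxy)silane | CC=C(CC)O[Si](C)(C)C | intermediate
20 | malonyl dichloride | O=C(Cl)CC(=O)Cl | starting material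
21 | 4-methyl-3,5-dioxoheptanoyl chloride | CCC(=O)C(C)C(=O)CC(=O)Cl | intermediate (not isolated)
22 | 6-ethyl-4-hydroxy-5-methyl-2H-pyran-2-one | CCc1oc(=O)cc(O)c1C | intermediate
23 | 1-[(2R)-4,6-dihydroxy-7-(methoxymethyl)-2-(prop-1-en-2-yl)-2,3-dihydro-1-benzofuran-5-yl]-2-methylpropan-1-one | C=C(C)[C@H]1Cc2c(O)c(C(=O)C(C)C)c(O)c(COC)c2O1 | intermediate (not isolated)
24 | (2R)-4-hydroxy-7-methylidene-5-(2-methylpropanoyl)-2-(prop-1-en-2-yl)-3,7-dihydro-1-benzofuran-6(2H)-one | C=C(C)[C@H]1CC2=C(O1)C(=C)C(=O)C(C(=O)C(C)C)=C2O | intermediate (not isolated)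
25 | 3-{[(2R)-4,6-dihydroxy-5-(2-methylpropanoyl)-2-(prop-1-en-2-yl)-2,3-dihydro-1-benzofuran-7-yl]methyl}-6-ethyl-4-hydroxy-5-methyl-2H-pyran-2-one | C=C(C)[C@H]1Cc2c(O)c(C(=O)C(C)C)c(O)c(Cc3c(O)c(C)c(CC)oc3=O)c2O1 | target

**Step count:** 14 steps in total. The longest linear sequence is 9 steps (steps 1–4, 8–11, 14).

**Steps most likely to fail**

Step 8.
- What may go wrong: palladation of the C–H squeezed between the palladium-bearing carbon and an OMOM-bearing carbon may be slow. Opening of the neopentyl-like epoxide by the palladacycle may also be sluggish. Simple reduction of the iodide, norbornene-retaining pathways or β-hydride loss from the palladium alkoxide could then take over.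
- Fallback: it closes the same ring from the oxygen side with known chemistry, setting out from 6 and returning at 11.
- Copper-catalysed hydroxylation of 6 (CuI, 1,10-phenanthroline, KOH, DMSO–H2O, 100 °C) should give 3,5-bis(methoxymethoxy)-2-(methoxymethyl)phenol F1.
- Palladium-catalysed O-allylation with tert-butyl 2-methylbut-3-en-2-yl carbonate (Pd(PPh3)4, THF, 0 °C) should give the 1,1-dimethylallyl aryl ether F2.
- Aromatic Claisen rearrangement of this ether (xylene, 130 °C) can end only at the one free ortho carbon and should give the ortho-prenylphenol F3.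
- Acetylation (Ac2O, pyridine) gives the aryl acetate F4.
- Shi epoxidation with the enantiomer of the D-fructose-derived ketone (KHSO5, K2CO3, aqueous MeCN, 0 °C) should give the (S)-epoxide F5.
- K2CO3 in MeOH frees the phenoxide, which opens the epoxide 5-exo at the secondary carbon with inversion to the (R)-carbinol F6.
- TESOTf and 2,6-lutidine convert this carbinol into 11.

Step 14.
- What may go wrong: acid may add to, or shift, the isopropenyl double bond during the two acidic stages. Ionisation of the benzylic ether may be slow, so that self-reaction of the quinone methide or side reactions of the pyranone compete with C–C bond formation.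
- Fallback: it moves the C–C bond formation to basic medium, setting out from 23 (now isolated after stage a) and returning at 25.
- Stirring 23 with sodium p-toluenesulfinate in acetic acid at room temperature should give the benzylic sulfone 1-[(2R)-4,6-dihydroxy-7-{[(4-methylphenyl)sulfonyl]methyl}-2-(prop-1-en-2-yl)-2,3-dihydro-1-benzofuran-5-yl]-2-methylpropan-1-one F7. This is a bench-stable member of the 2-(sulfonylmethyl)phenol class of quinone methide precursors.
- With K2CO3 and 22 in MeCN at room temperature the phenoxide expels sulfinate, 24 is regenerated without acid, and the pyranone anion adds through C3 to give 25.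

Step 9.
- What may go wrong: proton transfer from the enolisable anhydride to the hindered aryllithium, and slow attack at a branched acyl carbon flanked by two ortho acetals, would simply return protonated starting material.
- Fallback: it changes the oxidation level of the electrophile, setting out from 11 (lithiated to 13 as before) and returning at 14.
- Quenching 13 with isobutyraldehyde at −78 °C should give the benzylic carbinol 1-[(2R)-7-(methoxymethyl)-4,6-bis(methoxymethoxy)-2-{2-[(triethylsilyl)oxy]propan-2-yl}-2,3-dihydro-1-benzofuran-5-yl]-2-methylpropan-1-ol F8. It forms as both carbinol epimers, which is of no consequence.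
- Dess–Martin oxidation (CH2Cl2, NaHCO3, rt) converts this carbinol into 14.

**Further compounds**
F1 | step 8 | 3,5-bis(methoxymethoxy)-2-(methoxymethyl)phenol | COCc1c(O)cc(OCOC)cc1OCOC
F2 | step 8 | 1-(methoxymethyl)-2,4-bis(methoxymethoxy)-6-[(2-methylbut-3-en-2-yl)oxy]benzene | C=CC(C)(C)Oc1cc(OCOC)cc(OCOC)c1COC
F3 | step 8 | 3,5-bis(methoxymethoxy)-2-(methoxymethyl)-6-(3-methylbut-2-en-1-yl)phenol | CC(C)=CCc1c(O)c(COC)c(OCOC)cc1OCOC
F4 | step 8 | 3,5-bis(methoxymethoxy)-2-(methoxymethyl)-6-(3-methylbut-2-en-1-yl)phenyl acetate | CC(C)=CCc1c(OC(C)=O)c(COC)c(OCOC)cc1OCOC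
F5 | step 8 | 2-{[(2S)-3,3-dimethyloxiran-2-yl]methyl}-3,5-bis(methoxymethoxy)-6-(methoxymethyl)phenyl acetate | CC1(C)O[C@H]1Cc2c(OC(C)=O)c(COC)c(OCOC)cc2OCOC
F6 | step 8 | 2-[(2R)-7-(methoxymethyl)-4,6-bis(methoxymethoxy)-2,3-dihydro-1-benzofuran-2-yl]propan-2-ol | CC(C)(O)[C@H]1Cc2c(OCOC)cc(OCOC)c(COC)c2O1
F7 | step 14 | 1-[(2R)-4,6-dihydroxy-7-{[(4-methylphenyl)sulfonyl]methyl}-2-(prop-1-en-2-yl)-2,3-dihydro-1-benzofuran-5-yl]-2-methylpropan-1-one | C=C(C)[C@H]1Cc2c(O)c(C(=O)C(C)C)c(O)c(CS(=O)(=O)c3ccc(C)cc3)c2O1
F8 | step 9 | 1-[(2R)-7-(methoxymethyl)-4,6-bis(methoxymethoxy)-2-{2-[(triethylsilyl)oxy]propan-2-yl}-2,3-dihydro-1-benzofuran-5-yl]-2-methylpropan-1-ol | CC[Si](CC)(CC)OC(C)(C)[C@H]1Cc2c(OCOC)c(C(O)C(C)C)c(OCOC)c(COC)c2O1
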